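**Retrosynthetic overview**
1. Last ring: the 5,6-dihydro-2H-pyran-2-one (O5–C1(=O)–C2=C3–C4–C5) is closed at the end by lactonisation of O5 onto a (Z)-C2=C3 methyl ester when the C5/C6 acetonide is removed; C1–C2 come from a Z-selective olefination of a C3 aldehyde.
2. Key disconnection C9–C10: the (E)-C8=C9 alkene joins ring carbon C7 of the tetrahydrofuran to the oxygenated carbinol C10, which lies anti to the C11 acetate. This (E)-allylic, anti-1,2-dioxygenated unit is the product pattern of a three-component reductive coupling of a C7-ethynyl group, (R)-2-acetoxypropanal (C10–C12) and a silane; the silyl group on O10 is then exchanged for benzoyl.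
3. The tetrahydrofuran ring (O, C4, C5, C6, C7; all four substituents cis) is not built but taken from D-mannose (sugar C4, C3, C2, C1). C7–C8 comes from acetylide addition to the mannonolactone, C7–H from hydride reduction of the hemiketal on the open face, and sugar C6 is excised to reveal C3.
4. Ring order: tetrahydrofuran (chiral pool), then the side chain (key step), then the dihydropyranone.

Key step: step 6

Remark on numbering: the target is numbered along its twelve-carbon chain, C1 = lactone carbonyl to C12 = methyl. The ring oxygen bridges C4 and C7, O5 is the lactone oxygen, C6 carries the free hydroxyl, C10 the benzoate and C11 the acetate; the target is (4R,5R,6R,7S,10S,11R), 8E. Diacetone-D-mannose and (R)-but-3-en-2-ol are assumed to be purchased.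

**Route**

Step 1
Reactants: 1 2,3:5,6-di-O-isopropylidene-α-D-mannofuranose
Product: 2 2,3:5,6-di-O-isopropylidene-D-mannono-1,4-lactone
Conditions: TEMPO (cat.), PhI(OAc)2, CH2Cl2, rt
Reagents that add atoms: none
Why: Oxoammonium (TEMPO/PhI(OAc)2) oxidation of a lactol to the lactone; no stereocentre is touched and both acetonides should tolerate the weakly acidic medium.

Step 2
Reactants: 2 2,3:5,6-di-O-isopropylidene-D-mannono-1,4-lactone; 3 ethynylmagnesium bromide (HC≡CMgBr)
Product: 4 1-C-ethynyl-2,3:5,6-di-O-isopropylidene-D-mannofuranose (hemiketal, anomers)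
Conditions: THF, −78 → −20 °C; aq. NH4Cl
Reagents that add atoms: none
Why: Acetylide 1,2-addition to a γ-lactone should stop at the hemiketal because the magnesium hemiketalate is stable at low temperature; the new anomeric centre is unimportant since it is planarised in step 3.

Step 3
Reactants: 4 1-C-ethynyl-2,3:5,6-di-O-isopropylidene-D-mannofuranose; 5 triethylsilane
Product: 6 (2,3:5,6-di-O-isopropylidene-β-D-mannofuranosyl)ethyne
Conditions: BF3·OEt2, CH2Cl2/MeCN, −78 → −40 °C
Reagents that add atoms: none
Why: Lewis-acid-mediated silane reduction of a hemiketal through the furanosyl oxocarbenium ion (C-glycoside synthesis): hydride should attack the convex face, anti to the cis-fused 2,3-dioxolane and to the C4 side chain, so the ethynyl group ends on the crowded face and C7 is set all-cis (S).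

Step 4
Reactants: 7 (R)-but-3-en-2-ol
Product: 8 (R)-but-3-en-2-yl acetate
Conditions: Ac2O, pyridine, DMAP (cat.), CH2Cl2, 0 °C → rt
Reagents that add atoms: acetic anhydride, CC(=O)OC(C)=O
Why: DMAP-catalysed O-acetylation; the C–O bond of the stereocentre (future C11) is not broken, so configuration is retained.

Step 5
Reactants: 8 (R)-but-3-en-2-yl acetate
Product: 10 (R)-2-acetoxypropanal, via ozonide 9 (not isolated)
Conditions: O3, CH2Cl2, −78 °C; then PPh3, −78 °C → rt
Reagents that add atoms: ozone, [O-][O+]=O
Why: Ozonolysis with reductive work-up (Criegee mechanism) cleaves the vinyl group to the aldehyde under neutral conditions that should not epimerise the α-acyloxy stereocentre; the aldehyde is used at once.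

Step 6
Reactants: 6 (2,3:5,6-di-O-isopropylidene-β-D-mannofuranosyl)ethyne; 10 (R)-2-acetoxypropanal; 5 triethylsilane
Product: 11 (1E,3S,4R)-4-acetoxy-1-(2,3:5,6-di-O-isopropylidene-β-D-mannofuranosyl)-3-(triethylsilyloxy)pent-1-ene
Conditions: Ni(cod)2 (10 mol%), IMes (1,3-dimesitylimidazol-2-ylidene, 10 mol%), THF, rt, slow addition of 6
Reagents that add atoms: none
Why: This is the nickel-catalysed three-component reductive coupling of a terminal alkyne, an aldehyde and a silane, a known route to (E)-allylic silyl ethers that also covers α-oxygenated aldehydes: zerovalent nickel bearing the small carbene IMes binds 6 and 10, oxidative cyclisation forms the C9–C10 bond in a five-membered oxanickelacycle, σ-bond metathesis of its Ni–O bond with Et3Si–H places the silyl group on O10, and C–H reductive elimination releases 11 and the catalyst. No ring of the product is closed (only the transient oxanickelacyclopentene forms), and the net cis addition of H to C8 and of the carbinol carbon to C9 fixes the (E)-alkene. The new stereocentre C10 is controlled by C11 of the aldehyde: in the polar Felkin–Anh arrangement the C11–OAc bond lies anti to the forming bond and the alkyne carbon passes the small hydrogen, which should give the 10S,11R (anti) isomer. Regioselectivity (bond at the terminal carbon C9, not C8) is secured by the small carbene ligand and by the bulky branched C7 substituent staying remote from the aldehyde. Chemoselectivity is secured by running the step before any enoate or free hydroxyl exists, with the ring ether, acetonides and acetate inert to the catalyst. Slow addition of the alkyne should keep nickel-mediated alkyne oligomerisation behind the cross-coupling.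

Step 7
Reactants: 11 (1E,3S,4R)-4-acetoxy-1-(2,3:5,6-di-O-isopropylidene-β-D-mannofuranosyl)-3-(triethylsilyloxy)pent-1-ene
Product: 12 (1E,3S,4R)-4-acetoxy-1-(2,3:5,6-di-O-isopropylidene-β-D-mannofuranosyl)pent-1-en-3-ol
Conditions: HF·pyridine, pyridine, THF, 0 °C
Reagents that add atoms: none
Why: Fluoride cleavage of the triethylsilyl ether under buffered acidic conditions should leave both acetonides and the neighbouring acetate in place and avoids base-induced acetyl migration.

Step 8
Reactants: 12 (1E,3S,4R)-4-acetoxy-1-(2,3:5,6-di-O-isopropylidene-β-D-mannofuranosyl)pent-1-en-3-ol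
Product: 13 (1E,3S,4R)-4-acetoxy-3-benzoyloxy-1-(2,3:5,6-di-O-isopropylidene-β-D-mannofuranosyl)pent-1-ene
Conditions: BzCl, pyridine, DMAP (cat.), CH2Cl2, 0 °C
Reagents that add atoms: benzoyl chloride, O=C(Cl)c1ccccc1
Why: DMAP-catalysed benzoylation of the secondary allylic alcohol should outrun O-to-O acetyl migration at 0 °C, and C10 keeps its configuration because its C–O bond is not broken.

Step 9
Reactants: 13 (1E,3S,4R)-4-acetoxy-3-benzoyloxy-1-(2,3:5,6-di-O-isopropylidene-β-D-mannofuranosyl)pent-1-ene
Product: 15 C3 aldehyde (β-D-lyxo-pentodialdofuranosyl C-glycoside), via 5,6-diol 14 (not isolated)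
Conditions: H5IO6, EtOAc, rt
Reagents that add atoms: none
Why: One-pot selective hydrolysis of the terminal, more labile dioxolane and periodate glycol cleavage (Malaprade reaction) excises sugar C6; the ring-fused acetonide, both esters and the alkene should be inert.

Step 10
Reactants: 15 C3 aldehyde; 16 methyl bis(2,2,2-trifluoroethyl)phosphonoacetate
Product: 17 methyl (Z)-enoate (C1–C12 skeleton complete, C5/C6 acetonide)
Conditions: KN(SiMe3)2, 18-crown-6, THF, −78 °C
Reagents that add atoms: none
Why: Still–Gennari variant of the Horner–Wadsworth–Emmons reaction: the electron-poor phosphonate eliminates fast from the kinetic adduct to give the (Z)-enoate, and at −78 °C with the preformed potassium phosphonate the C4 centre α to the aldehyde should not epimerise.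

Step 11
Reactants: 17 methyl (Z)-enoate
Product: 19 target (CNP0151877.1), via dihydroxy (Z)-ester 18 (not isolated)
Conditions: TFA/H2O (9:1), CH2Cl2, 0 °C → rt
Reagents that add atoms: none
Why: Acid hydrolysis of the dioxolane followed by spontaneous acid-catalysed lactonisation of the C5 hydroxyl onto the (Z)-ester closes the six-membered ring (cis-fused); the C6 hydroxyl would need a seven-membered ring and stays free, and no stereocentre is affected.

**Compound list**
1 | 2,3:5,6-di-O-isopropylidene-α-D-mannofuranose (diacetone-D-mannose) | O[C@H]1O[C@H]([C@H]3COC(C)(C)O3)[C@@H]2OC(C)(C)O[C@H]12 | starting material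
2 | 2,3:5,6-di-O-isopropylidene-D-mannono-1,4-lactone | O=C1O[C@H]([C@H]3COC(C)(C)O3)[C@@H]2OC(C)(C)O[C@H]12 | intermediate
3 | ethynylmagnesium bromide | C#C[Mg]Br | starting material
4 | 1-C-ethynyl-2,3:5,6-di-O-isopropylidene-D-mannofuranose (hemiketal, mixture at the anomeric carbon) | C#CC1(O)O[C@H]([C@H]3COC(C)(C)O3)[C@@H]2OC(C)(C)O[C@H]12 | intermediate
5 | triethylsilane | CC[SiH](CC)CC | starting material
6 | (2,3:5,6-di-O-isopropylidene-β-D-mannofuranosyl)ethyne (ethynyl cis to the ring dioxolane and to the C4 side chain; C7 S) | C#C[C@@H]1O[C@H]([C@H]3COC(C)(C)O3)[C@@H]2OC(C)(C)O[C@H]12 | intermediate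
7 | (R)-but-3-en-2-ol | C[C@@H](O)C=C | starting material
8 | (R)-but-3-en-2-yl acetate | CC(=O)O[C@H](C)C=C | intermediate
9 | 3-[(1R)-1-acetoxyethyl]-1,2,4-trioxolane (ozonide, mixture at the ring carbon) | CC(=O)O[C@H](C)C1OCOO1 | intermediate
10 | (R)-2-acetoxypropanal | CC(=O)O[C@H](C)C=O | intermediate
11 | (1E,3S,4R)-4-acetoxy-1-(2,3:5,6-di-O-isopropylidene-β-D-mannofuranosyl)-3-(triethylsilyloxy)pent-1-ene (C10 S, C11 R) | CC(=O)O[C@H](C)[C@H](/C=C/[C@@H]1O[C@H]([C@H]3COC(C)(C)O3)[C@@H]2OC(C)(C)O[C@H]12)O[Si](CC)(CC)CC | intermediate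
12 | (1E,3S,4R)-4-acetoxy-1-(2,3:5,6-di-O-isopropylidene-β-D-mannofuranosyl)pent-1-en-3-ol | CC(=O)O[C@H](C)[C@H](/C=C/[C@@H]1O[C@H]([C@H]3COC(C)(C)O3)[C@@H]2OC(C)(C)O[C@H]12)O | intermediate
13 | (1E,3S,4R)-4-acetoxy-3-benzoyloxy-1-(2,3:5,6-di-O-isopropylidene-β-D-mannofuranosyl)pent-1-ene | CC(=O)O[C@H](C)[C@H](/C=C/[C@@H]1O[C@H]([C@H]3COC(C)(C)O3)[C@@H]2OC(C)(C)O[C@H]12)OC(=O)c1ccccc1 | intermediate
14 | (1E,3S,4R)-4-acetoxy-3-benzoyloxy-1-(2,3-O-isopropylidene-β-D-mannofuranosyl)pent-1-ene (5,6-diol) | CC(=O)O[C@H](C)[C@H](/C=C/[C@@H]1O[C@H]([C@H](O)CO)[C@@H]2OC(C)(C)O[C@H]12)OC(=O)c1ccccc1 | intermediate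
15 | (1E,3S,4R)-4-acetoxy-3-benzoyloxy-1-(2,3-O-isopropylidene-β-D-lyxo-pentodialdo-1,4-furanosyl)pent-1-ene (C3 aldehyde) | CC(=O)O[C@H](C)[C@H](/C=C/[C@@H]1O[C@H](C=O)[C@@H]2OC(C)(C)O[C@H]12)OC(=O)c1ccccc1 | intermediate
16 | methyl bis(2,2,2-trifluoroethyl)phosphonoacetate | COC(=O)CP(=O)(OCC(F)(F)F)OCC(F)(F)F | starting material
17 | methyl (Z)-enoate: as 15 with the aldehyde replaced by (Z)-CH=CH–CO2Me (C3=C2–C1), C5/C6 still as acetonide | CC(=O)O[C@H](C)[C@H](/C=C/[C@@H]1O[C@H](/C=C\C(=O)OC)[C@@H]2OC(C)(C)O[C@H]12)OC(=O)c1ccccc1 | intermediate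
18 | dihydroxy (Z)-ester: as 17 with free C5 and C6 hydroxyls | CC(=O)O[C@H](C)[C@H](/C=C/[C@@H]1O[C@H](/C=C\C(=O)OC)[C@H](O)[C@@H]1O)OC(=O)c1ccccc1 | intermediate
19 | (2S,3R,3aR,7aR)-2-[(1E,3S,4R)-4-acetoxy-3-(benzoyloxy)pent-1-en-1-yl]-3-hydroxy-2,3,3a,7a-tetrahydro-5H-furo[3,2-b]pyran-5-one (CNP0151877.1) | CC(=O)O[C@H](C)[C@H](/C=C/[C@@H]1O[C@@H]2C=CC(=O)O[C@@H]2[C@@H]1O)OC(=O)c1ccccc1 | target

**Step count and risks**
Total: 11 steps. Longest linear sequence: 9 steps (1 to 19 through steps 1, 2, 3, 6, 7, 8, 9, 10, 11); the aldehyde branch (steps 4, 5) joins at step 6.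

Steps most likely to fail:

1. Step 6. The coupling relies on substrate control only, so facial selectivity at C10 may be poor. The terminal alkyne may also oligomerise on nickel, and the α-acyloxy aldehyde may be eroded by the carbene ligand. Fallback: the fragment union is moved to a chromium-mediated alkenylation. Starting from 6, palladium-catalysed hydrostannation (Bu3SnH, PdCl2(PPh3)2 cat., divalent palladium precatalyst, THF) should give the (E)-2-(tributylstannyl)vinyl C-glycoside F1. Iododestannylation (I2, CH2Cl2, 0 °C) gives the (E)-2-iodovinyl C-glycoside F2. Nozaki–Hiyama–Kishi coupling of F2 with aldehyde 10 (CrCl2, NiCl2 cat., DMSO, rt; a chiral sulfonamide ligand on chromium can be added if Felkin–Anh control is insufficient) forms the same C9–C10 bond with retention of the (E)-geometry. This returns to the route at alcohol 12.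

2. Step 3. The terminal acetonide may be lost to the Lewis acid, or hydride delivery to the oxocarbenium ion may not be fully face-selective. Fallback: C7 is set by ring closure instead of reduction. Starting from lactol 1, ethynylmagnesium bromide adds to the open-chain aldehyde form to give the (3R)-1,2-dideoxy-4,5:7,8-di-O-isopropylidene-oct-1-yne-3,6-diol F3 (separated from its C3 epimer if both form). TsCl in pyridine should sulfonylate the less hindered propargylic hydroxyl to the propargylic tosylate F4, which is not isolated. The remaining hydroxyl then displaces the tosylate with inversion (intramolecular SN2, 5-exo-tet) and closes the tetrahydrofuran, returning to the route at 6.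

3. Step 10. Under the basic phosphonate conditions the aldehyde may epimerise at C4 or lose the β-oxygen by elimination, and Z-selectivity may be incomplete. Fallback: the anionic phosphonate olefination is replaced by the base-free Wittig reaction. Starting from 15, methyl (triphenylphosphoranylidene)acetate in methanol at 0 °C should give mainly the (Z)-enoate, as is usual for α-alkoxy aldehydes in methanol. This returns to the route at 17 and makes no new compound (F0); any (E)-isomer is removed after step 11 because only the (Z)-ester lactonises.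

**Further compounds**
F1 | step 6 | (E)-2-(tributylstannyl)vinyl 2,3:5,6-di-O-isopropylidene-β-D-mannofuranoside (C-glycoside) | CCCC[Sn](CCCC)(CCCC)/C=C/[C@@H]1O[C@H]([C@H]3COC(C)(C)O3)[C@@H]2OC(C)(C)O[C@H]12
F2 | step 6 | (E)-2-iodovinyl 2,3:5,6-di-O-isopropylidene-β-D-mannofuranoside (C-glycoside) | I/C=C/[C@@H]1O[C@H]([C@H]3COC(C)(C)O3)[C@@H]2OC(C)(C)O[C@H]12
F3 | step 3 | (3R)-1,2-dideoxy-4,5:7,8-di-O-isopropylidene-oct-1-yne-3,6-diol (D-manno-derived) | C#C[C@@H](O)[C@H]1OC(C)(C)O[C@H]1[C@H](O)[C@H]2COC(C)(C)O2
F4 | step 3 | 3-O-(p-toluenesulfonyl) derivative of F3 (propargylic tosylate) | C#C[C@@H](OS(=O)(=O)c1ccc(C)cc1)[C@H]2OC(C)(C)O[C@H]2[C@H](O)[C@H]3COC(C)(C)O3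
F0 | step 10 | none | none
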